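(The data were computed for substances that don't exist.)

Two incoming ligands go into each complex with two exchanged, and 0.900 equiv are charged per starting complex, so this flask is judged here by the ligand ceiling, the incoming ligand charged per starting complex divided by two: 0.450 of the charge.

| setting | south-west | north | flask |
|---|---|---|---|
| starting complex | 0.10 M | 0.10 M | 0.10 M |
| incoming ligand | 0.90 equiv | 0.90 equiv | 0.900 equiv |
| leaving ligand | 1 equiv | 0.50 equiv | 1.00 equiv |
| capture agent | 0.10 M | 0.10 M | 0.100 M |
| temperature | 70 °C | 65 °C | 70 °C |
| remark | the very flask that is asked about, followed so far | run made earlier |  |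
| time |  |  | 25 h |

| south-west: time / h | south-west: complex with two exchanged / % | north: time / h | north: complex with two exchanged / % |
|---|---|---|---|
| 2.00 | 10.2 | 2.00 | 6.7 |
| 5.00 | 20.9 | 6.00 | 16.9 |
| 10.0 | 24.3 | 12.0 | 22.1 |
| 15.0 | 23.5 | 20.0 | 22.8 |

(each reading ± 0.5 percentage points)

- midnight: at 25 h raise the temperature by 10 K, then wait 2.0 d
- dusk: at 25 h take out 90% of the leaving ligand then present, then wait 2.0 d
- winter: change nothing and wait 2.0 d more
- spring: at 25 h add incoming ligand, 50.0% of the amount charged, then wait 2.0 d

1. complex with two exchanged, in percent of the starting complex first charged, at 25 h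
2. which option adds most complex with two exchanged ("none" when 2 percentage points or less is all one gets) (midnight / dusk / winter / spring / none)
3. complex with two exchanged present, in percent of the starting complex first charged, after dusk
4. complex with two exchanged present, in percent of the starting complex first charged, after winter

- the volume of additions can be left aside
- the earlier runs were read with a standard deviation of 0.5 percentage points

Two extreme versions can be solved in the head. In the first, each complex touched takes its second ligand at once, and complex with two exchanged reaches the ceiling. In the second, the first exchange takes the charge of incoming ligand before any second exchange starts: 0.900 equiv of complex with one exchanged stands, and none with two exchanged. The real flask lies between.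

The south-west run, which is this flask followed so far, reads 24.3% at 10.0 h and 23.5% at 15.0 h. That is a difference of 0.8 points against a scatter of 0.5 points on each reading, so it reads as a plateau near 23.9%, which is 0.531 of the ceiling. The north run, on the same ligand charge with half the leaving ligand at 65 °C, reads 0.507 of it.

This reckoning therefore commits to the plateau for now, after winter and after dusk. Midnight and dusk leave the ligand charge, and so the ceiling, where it stands. Spring lifts the ceiling to 0.675, and at the same share that gives 35.8%, a gain of 12 points.

The forecast gives 21.8% for now (range 20.3% to 23%), 22% after dusk and 16% after winter, each lower than the plateau of this reckoning, after winter by 7.9 points. It also names spring: “Fresh incoming ligand attacks the actual limitation”.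

The flask gives 23.8% at 25 h, with spring adding 8.4 points.

    starting complex + incoming ligand → leaving ligand + complex with one exchanged (k = 0.00160 M⁻¹ s⁻¹, Ea = 70.0 kJ mol⁻¹)
    complex with one exchanged + incoming ligand → leaving ligand + complex with two exchanged (k = 0.00130 M⁻¹ s⁻¹, Ea = 89.0 kJ mol⁻¹)
    complex with two exchanged + incoming ligand → leaving ligand + complex with three exchanged (k = 1.00 × 10⁻⁴ M⁻¹ s⁻¹, Ea = 92.0 kJ mol⁻¹)
    complex with one exchanged + capture agent → trapped intermediate (k = 1.40 × 10⁻⁴ M⁻¹ s⁻¹, Ea = 94.0 kJ mol⁻¹)
    leaving ligand + starting complex → side product (k = 6.80 × 10⁻⁵ M⁻¹ s⁻¹, Ea = 98.0 kJ mol⁻¹)
    (constants at 70 °C)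

After dusk the flask holds 23.8% and after winter 23.8%, where the forecast had 16%. At 25.0 h the flask keeps 0.150% of its incoming ligand, the limiting reagent. Its complex with two exchanged stands at 0.529 of the ligand ceiling. A neighbouring flask on the same ligand charge, with 4.00 equiv of capture agent, gives 19.5%, which is 0.433 of that ceiling.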